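(The runs were computed for an exercise, noise included.)

22.7 min is the number I go by: it is τ, my estimate of the time in which south, at 20 mM, would turn over its whole substrate charge at the average pace read over the alpha run and scaled to that concentration, a pseudo-first-order time constant, since I freeze reagent and catalyst at their charges and let the substrate fraction fall.

| flask | substrate | reagent | catalyst | remark | time |
|---|---|---|---|---|---|
| alpha | 13 mM | 1 equiv | 0.2 mol% | run made earlier |  |
| theta | 10 mM | 1 equiv | 0.2 mol% | run made earlier |  |
| east | 20 mM | 0.330 equiv | 0.05 mol% |  | 8.0 min |
| south | 20 mM | 1.00 equiv | 0.2 mol% |  | 8.0 min |

- alpha (time / min: target / %): 0.667: 3.7; 1.33: 3.9; 2.00: 6.3; 3.00: 8.6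
- theta (time / min: target / %): 0.667: 1.3; 1.33: 4.2; 2.00: 5.4; 3.00: 6.8

(standard deviation of a reading: 0.5 percentage points)

- the winner by amount of target, in percent of the substrate charged; "neither" if no more than 2 percentage points parts them (east / south / neither)
- how much target is there at the end, in percent of the substrate charged: east
- how much target is there at the end, in percent of the substrate charged: south

- the numbers in the tables scatter with a standard deviation of 0.5 percentage points

I take τ from the alpha run, which reads 8.6% at 3.00 min, and I scale its pace, in fractions of the charge per minute, with the concentration; the theta run, scaled the same way, reads 22.1 min, so the two agree within the scatter.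

Two times then carry the comparison, the run's 8.0 min and τ, and in south the run lasts about a third of τ. The converted fraction is one minus exp(−time/τ):

south: 8.0 min / 22.7 min = 0.353, converted 29.7%

East has a quarter of south's catalyst loading and a third of its reagent, and the earlier runs hold both fixed, so I reckon east twice:

east, τ stretched by catalyst: 90.7 min, converted 8.44%

east, τ stretched by reagent too: 275 min, converted 2.87%

Even the higher east figure stands 21 points below south, which is more than the margin of 2 points, so I commit to south.

The forecast names south, with south at 31% (25% to 38%), slightly above my figure, and east at 8% (3% to 14%), and it notes “The catalyst and reagent orders are untested”.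

The flask gives 27.0% in south and 4.26% in east, so south wins.

    substrate + reagent + catalyst → catalyst + target (k = 2100 /M²/s)
    2 reagent → homo dimer (k = 0.150 /M/s)

At 8.00 min south still holds 73.0% of its substrate but 16.8% of its own reagent charge, beside 5.62 mM of homo dimer, so the reagent I froze did not stay at its charge. Put to the same flask read at 5.0 min, τ gives 19.8%, and the flask there stands at 22.2%.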